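The oxolan-2-one ring is read as the Baeyer–Villiger product of a cyclobutanone: without the ring oxygen O1, carbonyl C2, alkylidene C3, acetoxy-bearing C4 and isobutenyl-bearing C5 form a four-membered ketone that is the [2+2] adduct of (2-methylprop-1-enyl)ketene and an oxygenated allene. That cycloaddition makes the C2–C3 and C4–C5 bonds in one operation, with the allene's spare double bond as the exocyclic methylene and a chiral O-substituent setting C4; C5 is equilibrated trans. Oxygen insertion between C2 and C5, exchange of the auxiliary for acetate and cross-metathesis with a nerol-derived (R)-homoallylic acetate complete the target.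

Key step: step 4

Assumption: the allenyl ether 3 is taken to react through its s-trans conformer with the auxiliary C–H in the enol-ether plane, so that the aryl group covers one face; should the opposite face be preferred, the (R)-alcohol is used instead of 1 and nothing else changes.

Step 1
Reactants: 1 (1S)-1-[2,4,6-tri(propan-2-yl)phenyl]ethanol
Product: 2 2-[(1S)-1-(prop-2-yn-1-yloxy)ethyl]-1,3,5-tri(propan-2-yl)benzene
Conditions: NaH, propargyl bromide, THF/DMF, 0 °C to rt
Reagents that add atoms: propargyl bromide (3-bromoprop-1-yne), C#CCBr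
Why: Williamson etherification of the alkoxide with a primary propargylic bromide (SN2) should proceed without touching the carbinol stereocenter.

Step 2
Reactants: 2 2-[(1S)-1-(prop-2-yn-1-yloxy)ethyl]-1,3,5-tri(propan-2-yl)benzene
Product: 3 2-[(1S)-1-(propa-1,2-dien-1-yloxy)ethyl]-1,3,5-tri(propan-2-yl)benzene
Conditions: KOtBu (30 mol%), THF, rt
Reagents that add atoms: none
Why: Base-catalysed propargyl-to-allenyl isomerisation of a propargyl ether should stop at the alkoxyallene under catalytic KOtBu.

Step 3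
Reactants: 4 4-methylpent-3-enoic acid
Product: 5 4-methylpent-3-enoyl chloride
Conditions: (COCl)2, DMF (cat.), CH2Cl2, 0 °C to rt
Reagents that add atoms: oxalyl chloride, ClC(=O)C(=O)Cl
Why: Vilsmeier-catalysed acid chloride formation is mild enough to leave the β,γ-alkene in place.

Step 4
Reactants: 3 2-[(1S)-1-(propa-1,2-dien-1-yloxy)ethyl]-1,3,5-tri(propan-2-yl)benzene; 5 4-methylpent-3-enoyl chloride
Product: 8 (3R,4R)-2-methylidene-4-(2-methylprop-1-en-1-yl)-3-{(1S)-1-[2,4,6-tri(propan-2-yl)phenyl]ethoxy}cyclobutan-1-one, via ketene 6 (not isolated), via cis-cyclobutanone 7 (not isolated)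
Conditions: Et3N (2 equiv), CH2Cl2, 40 °C, 5 (1.5 equiv) added over 6 h; then DBU (5 mol%), 0 °C
Reagents that add atoms: none
Why: Et3N dehydrochlorinates 5 to vinylketene 6, whose electrophilic carbonyl carbon bonds to the nucleophilic central carbon of the enol-ether C=C of 3 while the ketene α-carbon bonds to the oxygen-bearing allene terminus in a concerted asynchronous [π2s+π2a] cycloaddition. The closest known reactions are the [2+2] cycloadditions of aldo- and vinylketenes with enol ethers (3-alkoxycyclobutanones) and of ketenes with allenes (2-alkylidenecyclobutanones). The four-membered ring is closed by cycloaddition, antarafacial on the ketene and suprafacial on the allene, and the untouched distal allene C=C remains as the exocyclic methylidene. C3 is set by the auxiliary, the ketene adding to the enol-ether face not covered by the triisopropylphenyl group; C4, expected mainly cis at first (7), is epimerisable next to the ketone and should be equilibrated by base to the more stable trans isomer 8. The step needs [2+2] rather than [4+2] periselectivity, addition to the oxygenated and not the distal C=C, and cross-reaction ahead of ketene dimerisation; the first two rest on the enol-ether HOMO of 3, the third on slow addition of 5 so that 6 stays dilute.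

Step 5
Reactants: 8 (3R,4R)-2-methylidene-4-(2-methylprop-1-en-1-yl)-3-{(1S)-1-[2,4,6-tri(propan-2-yl)phenyl]ethoxy}cyclobutan-1-one
Product: 9 (4S,5R)-3-methylidene-5-(2-methylprop-1-en-1-yl)-4-{(1S)-1-[2,4,6-tri(propan-2-yl)phenyl]ethoxy}oxolan-2-one
Conditions: 30% H2O2, AcOH, NaOAc, 0 to 10 °C
Reagents that add atoms: hydrogen peroxide, OO
Why: Baeyer–Villiger oxidation of the strained ketone should let the secondary allylic sp3 carbon migrate with retention in preference to the sp2 carbon, carrying the trans relationship into the lactone, while hydrogen peroxide in acetic acid at this temperature should leave the unstrained alkenes alone.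

Step 6
Reactants: 9 (4S,5R)-3-methylidene-5-(2-methylprop-1-en-1-yl)-4-{(1S)-1-[2,4,6-tri(propan-2-yl)phenyl]ethoxy}oxolan-2-one
Product: 10 (4S,5R)-4-hydroxy-3-methylidene-5-(2-methylprop-1-en-1-yl)oxolan-2-one
Conditions: CF3CO2H, CH2Cl2, 0 °C, short contact
Reagents that add atoms: none
Why: Acidolysis of the benzylic ether (E1) releases the stabilised 1-arylethyl cation, which loses a proton to the styrene, so the C4–O bond and its configuration stay intact.

Step 7
Reactants: 10 (4S,5R)-4-hydroxy-3-methylidene-5-(2-methylprop-1-en-1-yl)oxolan-2-one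
Product: 11 (4S,5R)-4-acetoxy-3-methylidene-5-(2-methylprop-1-en-1-yl)oxolan-2-one
Conditions: Ac2O, pyridine, CH2Cl2, 0 °C
Reagents that add atoms: acetic anhydride, CC(=O)OC(C)=O
Why: O-acetylation without a nucleophilic catalyst should avoid SN2' transposition of the resulting allylic acetate.

Step 8
Reactants: 12 nerol, (2Z)-3,7-dimethylocta-2,6-dien-1-ol
Product: 13 (2Z)-3,7-dimethylocta-2,6-dien-1-yl benzoate
Conditions: BzCl, pyridine, CH2Cl2, 0 °C to rt
Reagents that add atoms: benzoyl chloride, O=C(Cl)c1ccccc1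
Why: Acylation of the primary allylic alcohol installs the benzoate of the target and deactivates the proximal alkene for the next step.

Step 9
Reactants: 13 (2Z)-3,7-dimethylocta-2,6-dien-1-yl benzoate
Product: 14 (2Z,6E)-8-hydroxy-3,7-dimethylocta-2,6-dien-1-yl benzoate
Conditions: SeO2 (10 mol%), tBuOOH, salicylic acid (10 mol%), CH2Cl2, rt
Reagents that add atoms: tert-butyl hydroperoxide, CC(C)(C)OO
Why: Riley allylic oxidation (ene reaction, then [2,3] shift) should hydroxylate the (E)-methyl group of the more electron-rich distal trisubstituted alkene.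

Step 10
Reactants: 14 (2Z,6E)-8-hydroxy-3,7-dimethylocta-2,6-dien-1-yl benzoate
Product: 15 (2Z,6E)-3,7-dimethyl-8-oxoocta-2,6-dien-1-yl benzoate
Conditions: TEMPO (10 mol%), PhI(OAc)2, CH2Cl2, rt
Reagents that add atoms: none
Why: Oxoammonium oxidation of the allylic alcohol should give the enal without alkene isomerisation.

Step 11
Reactants: 15 (2Z,6E)-3,7-dimethyl-8-oxoocta-2,6-dien-1-yl benzoate
Product: 16 (2Z,6E,8R)-8-hydroxy-3,7-dimethylundeca-2,6,10-trien-1-yl benzoate
Conditions: allyltributylstannane, (R)-BINOL (20 mol%), Ti(OiPr)4 (10 mol%), 4 Å MS, CH2Cl2, −20 °C; aq. NaHCO3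
Reagents that add atoms: allyltributylstannane, C=CC[Sn](CCCC)(CCCC)CCCC
Why: Keck allylation, in which the (R)-BINOL titanium Lewis acid should direct the allyl group to the Re face of the α-branched enal and so set the (8R) carbinol.

Step 12
Reactants: 16 (2Z,6E,8R)-8-hydroxy-3,7-dimethylundeca-2,6,10-trien-1-yl benzoate
Product: 17 (2Z,6E,8R)-8-acetoxy-3,7-dimethylundeca-2,6,10-trien-1-yl benzoate
Conditions: Ac2O, pyridine, DMAP (cat.), CH2Cl2, rt
Reagents that add atoms: acetic anhydride, CC(=O)OC(C)=O
Why: Standard acetylation of the secondary allylic alcohol with retention.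

Step 13
Reactants: 11 (4S,5R)-4-acetoxy-3-methylidene-5-(2-methylprop-1-en-1-yl)oxolan-2-one; 17 (2Z,6E,8R)-8-acetoxy-3,7-dimethylundeca-2,6,10-trien-1-yl benzoate
Product: 18 (2Z,6E,8R,10E)-8-acetoxy-10-[(4S,5R)-4-acetoxy-5-(2-methylprop-1-en-1-yl)-2-oxooxolan-3-ylidene]-3,7-dimethyldeca-2,6-dien-1-yl benzoate
Conditions: second-generation Hoveyda–Grubbs catalyst (10 mol%), 2,6-dichloro-1,4-benzoquinone (10 mol%), CH2Cl2, 40 °C, 11 in excess
Reagents that add atoms: none
Why: Olefin cross-metathesis of the terminal alkene of 17 with the 1,1-disubstituted enoate alkene of 11 should give the E alkylidene lactone (chain anti to the lactone carbonyl), with the trisubstituted alkenes as spectators.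

Compound list
1 | (1S)-1-[2,4,6-tri(propan-2-yl)phenyl]ethanol | C[C@H](O)c1c(C(C)C)cc(C(C)C)cc1C(C)C | starting material
2 | 2-[(1S)-1-(prop-2-yn-1-yloxy)ethyl]-1,3,5-tri(propan-2-yl)benzene | C[C@H](OCC#C)c1c(C(C)C)cc(C(C)C)cc1C(C)C | intermediate
3 | 2-[(1S)-1-(propa-1,2-dien-1-yloxy)ethyl]-1,3,5-tri(propan-2-yl)benzene | C[C@H](OC=C=C)c1c(C(C)C)cc(C(C)C)cc1C(C)C | intermediate
4 | 4-methylpent-3-enoic acid | CC(C)=CCC(=O)O | starting material
5 | 4-methylpent-3-enoyl chloride | CC(C)=CCC(=O)Cl | intermediate
6 | 4-methylpenta-1,3-dien-1-one, (2-methylprop-1-enyl)ketene | CC(C)=CC=C=O | intermediate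
7 | (3R,4S)-2-methylidene-4-(2-methylprop-1-en-1-yl)-3-{(1S)-1-[2,4,6-tri(propan-2-yl)phenyl]ethoxy}cyclobutan-1-one (cis) | C=C1C(=O)[C@@H](C=C(C)C)[C@H]1O[C@@H](C)c2c(C(C)C)cc(C(C)C)cc2C(C)C | intermediate
8 | (3R,4R)-2-methylidene-4-(2-methylprop-1-en-1-yl)-3-{(1S)-1-[2,4,6-tri(propan-2-yl)phenyl]ethoxy}cyclobutan-1-one (trans) | C=C1C(=O)[C@H](C=C(C)C)[C@H]1O[C@@H](C)c2c(C(C)C)cc(C(C)C)cc2C(C)C | intermediate
9 | (4S,5R)-3-methylidene-5-(2-methylprop-1-en-1-yl)-4-{(1S)-1-[2,4,6-tri(propan-2-yl)phenyl]ethoxy}oxolan-2-one | C=C1C(=O)O[C@H](C=C(C)C)[C@H]1O[C@@H](C)c2c(C(C)C)cc(C(C)C)cc2C(C)C | intermediate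
10 | (4S,5R)-4-hydroxy-3-methylidene-5-(2-methylprop-1-en-1-yl)oxolan-2-one | C=C1C(=O)O[C@H](C=C(C)C)[C@H]1O | intermediate
11 | (4S,5R)-4-acetoxy-3-methylidene-5-(2-methylprop-1-en-1-yl)oxolan-2-one | C=C1C(=O)O[C@H](C=C(C)C)[C@H]1OC(C)=O | intermediate
12 | nerol, (2Z)-3,7-dimethylocta-2,6-dien-1-ol | CC(C)=CCC/C(C)=C\CO | starting material
13 | (2Z)-3,7-dimethylocta-2,6-dien-1-yl benzoate | CC(C)=CCC/C(C)=C\COC(=O)c1ccccc1 | intermediate
14 | (2Z,6E)-8-hydroxy-3,7-dimethylocta-2,6-dien-1-yl benzoate | OC/C(C)=C/CC/C(C)=C\COC(=O)c1ccccc1 | intermediate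
15 | (2Z,6E)-3,7-dimethyl-8-oxoocta-2,6-dien-1-yl benzoate | O=C/C(C)=C/CC/C(C)=C\COC(=O)c1ccccc1 | intermediate
16 | (2Z,6E,8R)-8-hydroxy-3,7-dimethylundeca-2,6,10-trien-1-yl benzoate | C=CC[C@@H](O)/C(C)=C/CC/C(C)=C\COC(=O)c1ccccc1 | intermediate
17 | (2Z,6E,8R)-8-acetoxy-3,7-dimethylundeca-2,6,10-trien-1-yl benzoate | C=CC[C@@H](OC(C)=O)/C(C)=C/CC/C(C)=C\COC(=O)c1ccccc1 | intermediate
18 | (2Z,6E,8R,10E)-8-acetoxy-10-[(4S,5R)-4-acetoxy-5-(2-methylprop-1-en-1-yl)-2-oxooxolan-3-ylidene]-3,7-dimethyldeca-2,6-dien-1-yl benzoate | CC(=O)O[C@H](C/C=C1/C(=O)O[C@H](C=C(C)C)[C@H]1OC(C)=O)/C(C)=C/CC/C(C)=C\COC(=O)c1ccccc1 | target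

Total step count: 13. Longest linear sequence: 7 steps (steps 1, 2, 4, 5, 6, 7, 13); the chain branch (steps 8 to 12, then 13) is 6 steps.

Steps most likely to fail

Step 4. The vinylketene may dimerise faster than it adds to the allenyl ether. It may also add across the unsubstituted C=C of the allene, or the auxiliary may discriminate the two faces only weakly. The fallback replaces the ketene by a keteniminium ion, which does not dimerise and is more electrophilic. Setting out from 5 (and 3), 5 is treated with dimethylamine to give N,N,4-trimethylpent-3-enamide F1. Tf2O and 2,4,6-collidine in CH2Cl2 convert this into the N,N-dimethylketeniminium triflate F2, which should undergo the same [2+2] cycloaddition with 3 to give the cyclobutaniminium triflate F3. Aqueous NaHCO3 hydrolysis and base equilibration come back to the route at 8. Diastereomers from either variant are separable because the auxiliary sits on the new stereocenter.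

Step 5. The sp2 carbon may migrate instead of the allylic sp3 carbon, giving the regioisomeric enol lactone. Peroxide may also add in conjugate fashion to the enone, or the isobutenyl group may be epoxidised. The fallback is a photochemical ring expansion setting out from 8. Irradiation in methanol (300 nm, NaHCO3) should cleave the bond between the carbonyl and the allylic sp3 carbon (Norrish α-cleavage), reclose to the oxacarbene and insert into methanol, giving the methyl acetal F4 with retention at the migrating carbon. PPTS in aqueous acetone gives the lactol F5, and MnO2 oxidises this allylic lactol, coming back to the route at 9.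

Step 13. Initiation on the hindered 1,1-disubstituted enoate may be slow, so that 17 homodimerises; the new double bond may also lose E/Z purity or migrate. The fallback is a temporary silicon tether with ring-closing metathesis, setting out from 10 and 16. Compound 16 is silylated with iPr2SiCl2 and imidazole to the chlorosilyl ether F6, and addition of 10 gives the mixed silaketal F7. The second-generation Hoveyda–Grubbs catalyst should close the eight-membered cyclic silaketal F8, in which the ring forces the chain cis to C4, that is, the required E alkylidene. HF·pyridine gives the diol F9, and Ac2O in pyridine acetylates both hydroxyls at once, coming back to the route at 18.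

Further compounds
F1 | step 4 | N,N,4-trimethylpent-3-enamide | CC(C)=CCC(=O)N(C)C
F2 | step 4 | N,N-dimethyl-(4-methylpenta-1,3-dien-1-ylidene)ammonium triflate | CC(C)=CC=C=[N+](C)C.[O-]S(=O)(=O)C(F)(F)F
F3 | step 4 | N,N-dimethyl cyclobutaniminium triflate corresponding to 8 | C=C1C(=[N+](C)C)[C@H](C=C(C)C)[C@H]1O[C@@H](C)c2c(C(C)C)cc(C(C)C)cc2C(C)C.[O-]S(=O)(=O)C(F)(F)F
F4 | step 5 | (4S,5R)-2-methoxy-3-methylidene-5-(2-methylprop-1-en-1-yl)-4-{(1S)-1-[2,4,6-tri(propan-2-yl)phenyl]ethoxy}oxolane (anomers) | C=C1C(OC)O[C@H](C=C(C)C)[C@H]1O[C@@H](C)c2c(C(C)C)cc(C(C)C)cc2C(C)C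
F5 | step 5 | (4S,5R)-3-methylidene-5-(2-methylprop-1-en-1-yl)-4-{(1S)-1-[2,4,6-tri(propan-2-yl)phenyl]ethoxy}oxolan-2-ol (anomers) | C=C1C(O)O[C@H](C=C(C)C)[C@H]1O[C@@H](C)c2c(C(C)C)cc(C(C)C)cc2C(C)C
F6 | step 13 | (2Z,6E,8R)-8-{[chlorodi(propan-2-yl)silyl]oxy}-3,7-dimethylundeca-2,6,10-trien-1-yl benzoate | C=CC[C@@H](O[Si](Cl)(C(C)C)C(C)C)/C(C)=C/CC/C(C)=C\COC(=O)c1ccccc1
F7 | step 13 | mixed di(propan-2-yl)silyl bis-ether of 10 and 16 | C=CC[C@@H](O[Si](C(C)C)(C(C)C)O[C@H]1C(=C)C(=O)O[C@@H]1C=C(C)C)/C(C)=C/CC/C(C)=C\COC(=O)c2ccccc2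
F8 | step 13 | eight-membered cyclic di(propan-2-yl)silaketal of F9 | CC(C)[Si]1(C(C)C)O[C@H](C/C=C2/C(=O)O[C@H](C=C(C)C)[C@H]2O1)/C(C)=C/CC/C(C)=C\COC(=O)c3ccccc3
F9 | step 13 | (2Z,6E,8R,10E)-8-hydroxy-10-[(4S,5R)-4-hydroxy-5-(2-methylprop-1-en-1-yl)-2-oxooxolan-3-ylidene]-3,7-dimethyldeca-2,6-dien-1-yl benzoate | O[C@H](C/C=C1/C(=O)O[C@H](C=C(C)C)[C@H]1O)/C(C)=C/CC/C(C)=C\COC(=O)c2ccccc2
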